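**Retrosynthetic overview**

1. Sarmentosumin B ⇒ C8–CH2 bond (ortho-quinone methide alkylation with salicyl alcohol, last step): (2S)-6-benzylated pinocembrin 14.
2. 14 ⇒ O1–C2 bond (chalcone-isomerase-type 6-endo oxa-Michael, the only ring closure; it sets C2 and decides 6- versus 8-substitution): open-chain benzylated chalcone 13.
3. 13 ⇒ Claisen–Schmidt: benzaldehyde + C-benzylated phloroacetophenone 10 ⇒ ortho-quinone methide alkylation of symmetric 2,4,6-trihydroxyacetophenone with the "trimer" benzylic alcohol 7.
4. 7 ⇒ chain grown from its far end: Friedel–Crafts benzylation of methyl salicylate with 2-(chloromethyl)phenyl acetate, LiAlH4, ortho-quinone methide alkylation of a second methyl salicylate, LiAlH4.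
5. Ring order: all benzene rings are bought; ring C (the pyranone) is closed late, after the C6 side chain is on and before the C8 benzyl is added.

Assumption: the sense of induction of the new ring closure in step 7 cannot be predicted with certainty; the tBu-pybox ligand is used as the enantiomer that delivers the 2S flavanone, as judged from the first run.

**Route**

Step 1
Reactants: 1 methyl salicylate; 2 2-(chloromethyl)phenyl acetate
Product: 3 methyl 5-[2-(acetyloxy)benzyl]-2-hydroxybenzoate
Conditions: ZnCl2 (10 mol%), neat 1 (20 equiv, excess distilled off and reused), 100 °C, N2 sweep, 2 added over 4 h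
Reagents that add atoms: none
Why: Lewis-acid Friedel–Crafts benzylation in which the salicylate reacts para to its OH (C5), while the acetate keeps the incoming ring a poor nucleophile so that, with the large excess of 1, chain growth stays low; no stereocentre is formed.

Step 2
Reactants: 3 methyl 5-[2-(acetyloxy)benzyl]-2-hydroxybenzoate
Product: 4 2-(hydroxymethyl)-4-(2-hydroxybenzyl)phenol
Conditions: LiAlH4 (3.5 equiv), THF, 0 °C to rt; aq. KNaC4H4O6 work-up at 0 °C (pH kept above 5)
Reagents that add atoms: none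
Why: LiAlH4 ester reduction turns the methyl ester into the benzylic alcohol and cleaves the aryl acetate in the same operation, giving the ortho-hydroxybenzyl alcohol needed for the next coupling; the diarylmethane link is inert and no stereocentre is formed.

Step 3
Reactants: 4 2-(hydroxymethyl)-4-(2-hydroxybenzyl)phenol; 1 methyl salicylate
Product: 6 methyl 2-hydroxy-5-[2-hydroxy-5-(2-hydroxybenzyl)benzyl]benzoate, via dimer ortho-quinone methide 5 (not isolated)
Conditions: TsOH·H2O (5 mol%), neat 1 (50 equiv, excess distilled off and reused), 80 °C, 4 added over 8 h as a solution in 1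
Reagents that add atoms: none
Why: Acid-catalysed dehydration of the ortho-hydroxybenzyl alcohol gives ortho-quinone methide 5, which the salicylate solvent takes up para to its OH (quinone methide Friedel–Crafts alkylation), and slow addition of 4 into a 50-fold excess of 1 keeps attack on the free phenol rings of 4 and 6 low; no stereocentre.

Step 4
Reactants: 6 methyl 2-hydroxy-5-[2-hydroxy-5-(2-hydroxybenzyl)benzyl]benzoate
Product: 7 2-(hydroxymethyl)-4-[2-hydroxy-5-(2-hydroxybenzyl)benzyl]phenol
Conditions: LiAlH4 (3 equiv), THF, 0 °C to rt; aq. KNaC4H4O6 work-up at 0 °C (pH kept above 5)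
Reagents that add atoms: none
Why: LiAlH4 reduction of the phenolic methyl ester to the benzylic alcohol gives the ortho-quinone methide precursor; the diarylmethane links are inert and no stereocentre is formed.

Step 5
Reactants: 7 2-(hydroxymethyl)-4-[2-hydroxy-5-(2-hydroxybenzyl)benzyl]phenol; 8 2,4,6-trihydroxyacetophenone
Product: 10 1-(2,4,6-trihydroxy-3-{2-hydroxy-5-[2-hydroxy-5-(2-hydroxybenzyl)benzyl]benzyl}phenyl)ethan-1-one, via side-chain ortho-quinone methide 9 (not isolated)
Conditions: ZnCl2 (1.5 equiv), 1,4-dioxane, 70 °C, 8 (3 equiv, excess recovered)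
Reagents that add atoms: none
Why: ZnCl2-promoted ortho-quinone methide formation and Friedel–Crafts (Michael-type) C-alkylation of the acylphloroglucinol; 8 has two equivalent ring positions, so only one mono-adduct is possible and excess 8 suppresses bis-alkylation; no stereocentre.

Step 6
Reactants: 10 1-(2,4,6-trihydroxy-3-{2-hydroxy-5-[2-hydroxy-5-(2-hydroxybenzyl)benzyl]benzyl}phenyl)ethan-1-one; 11 benzaldehyde
Product: 13 (E)-3-phenyl-1-(2,4,6-trihydroxy-3-{2-hydroxy-5-[2-hydroxy-5-(2-hydroxybenzyl)benzyl]benzyl}phenyl)prop-2-en-1-one, via aldol adduct 12 (not isolated)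
Conditions: LiN(SiMe3)2 (7.0 equiv), THF, −78 °C to 0 °C; then 11 (1.3 equiv), 0 °C to rt; 1 M HCl, 0 °C
Reagents that add atoms: none
Why: Claisen–Schmidt (aldol) condensation on the unprotected polyphenol as its lithium polyanion; the polyanionic chalcone cannot cyclise, E1cB dehydration of 12 gives the E-alkene, and the cold acid quench releases 13 without ring closure.

Step 7
Reactants: 13 (E)-3-phenyl-1-(2,4,6-trihydroxy-3-{2-hydroxy-5-[2-hydroxy-5-(2-hydroxybenzyl)benzyl]benzyl}phenyl)prop-2-en-1-one
Product: 14 (2S)-5,7-dihydroxy-6-{2-hydroxy-5-[2-hydroxy-5-(2-hydroxybenzyl)benzyl]benzyl}-2-phenylchroman-4-one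
Conditions: Sc(OTf)3 (10 mol%), the appropriate enantiomer of tBu-pybox (12 mol%), iPrOAc/MeCN 3:1, −20 °C; aq. NH4Cl
Reagents that add atoms: none
Why: Proposed new method: a chalcone-isomerase-type 6-endo oxa-Michael closure under two-point chiral Lewis acid control; Sc(OTf)3–pybox is expected to bind the carbonyl together with the ortho-phenol that carries the benzyl arm (the arm's own phenol adds a third contact), so the other ortho-OH, next to the free C–H and expected to be the kinetically favoured one in 3'-alkyl-2',4',6'-trihydroxychalcones, adds to Cβ and the arm ends at C6, while the ligand pocket exposes one enone face and sets C2 as S; the closest known reactions are the chiral Lewis acid and amine–thiourea catalysed oxa-Michael closures of ester-activated 2'-hydroxychalcones to flavanones and the Sc(OTf)3–pybox chelates of 2'-hydroxychalcones used for face-selective enone cycloadditions.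

Step 8
Reactants: 14 (2S)-5,7-dihydroxy-6-{2-hydroxy-5-[2-hydroxy-5-(2-hydroxybenzyl)benzyl]benzyl}-2-phenylchroman-4-one; 15 salicyl alcohol (2-hydroxybenzyl alcohol)
Product: 17 sarmentosumin B, via ortho-quinone methide 16 (not isolated)
Conditions: TsOH·H2O (5 mol%), HFIP/CH2Cl2 1:1, 0 °C to rt, 15 (1.3 equiv) added over 2 h
Reagents that add atoms: none
Why: Ortho-quinone methide Friedel–Crafts alkylation at C8, the only free carbon of the phloroglucinol ring and far more nucleophilic than the side-chain phenols; mild Brønsted acid at or below room temperature should not open the 5-hydroxyflavanone, so the 2S centre from step 7 is carried through.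

**Compound list**

1 | methyl salicylate (methyl 2-hydroxybenzoate) | COC(=O)c1ccccc1O | starting material
2 | 2-(chloromethyl)phenyl acetate (2-acetoxybenzyl chloride) | CC(=O)Oc1ccccc1CCl | starting material
3 | methyl 5-[2-(acetyloxy)benzyl]-2-hydroxybenzoate | COC(=O)c1cc(Cc2ccccc2OC(C)=O)ccc1O | intermediate
4 | 2-(hydroxymethyl)-4-(2-hydroxybenzyl)phenol | OCc1cc(Cc2ccccc2O)ccc1O | intermediate
5 | dimer ortho-quinone methide, 6-methylidene-4-(2-hydroxybenzyl)cyclohexa-2,4-dien-1-one | C=C1C=C(Cc2ccccc2O)C=CC1=O | intermediate (not isolated)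
6 | methyl 2-hydroxy-5-[2-hydroxy-5-(2-hydroxybenzyl)benzyl]benzoate | COC(=O)c1cc(Cc2cc(Cc3ccccc3O)ccc2O)ccc1O | intermediate
7 | 2-(hydroxymethyl)-4-[2-hydroxy-5-(2-hydroxybenzyl)benzyl]phenol | OCc1cc(Cc2cc(Cc3ccccc3O)ccc2O)ccc1O | intermediate
8 | 2,4,6-trihydroxyacetophenone | CC(=O)c1c(O)cc(O)cc1O | starting material
9 | side-chain ortho-quinone methide, 6-methylidene-4-[2-hydroxy-5-(2-hydroxybenzyl)benzyl]cyclohexa-2,4-dien-1-one | C=C1C=C(Cc2cc(Cc3ccccc3O)ccc2O)C=CC1=O | intermediate (not isolated)
10 | 1-(2,4,6-trihydroxy-3-{2-hydroxy-5-[2-hydroxy-5-(2-hydroxybenzyl)benzyl]benzyl}phenyl)ethan-1-one | CC(=O)c1c(O)cc(O)c(Cc2cc(Cc3cc(Cc4ccccc4O)ccc3O)ccc2O)c1O | intermediate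
11 | benzaldehyde | O=Cc1ccccc1 | starting material
12 | aldol adduct, racemic 3-hydroxy-3-phenyl-1-(2,4,6-trihydroxy-3-{2-hydroxy-5-[2-hydroxy-5-(2-hydroxybenzyl)benzyl]benzyl}phenyl)propan-1-one | O=C(CC(O)c1ccccc1)c1c(O)cc(O)c(Cc2cc(Cc3cc(Cc4ccccc4O)ccc3O)ccc2O)c1O | intermediate (not isolated)
13 | (E)-3-phenyl-1-(2,4,6-trihydroxy-3-{2-hydroxy-5-[2-hydroxy-5-(2-hydroxybenzyl)benzyl]benzyl}phenyl)prop-2-en-1-one | O=C(/C=C/c1ccccc1)c1c(O)cc(O)c(Cc2cc(Cc3cc(Cc4ccccc4O)ccc3O)ccc2O)c1O | intermediate
14 | (2S)-5,7-dihydroxy-6-{2-hydroxy-5-[2-hydroxy-5-(2-hydroxybenzyl)benzyl]benzyl}-2-phenylchroman-4-one | O=C1C[C@@H](c2ccccc2)Oc2cc(O)c(Cc3cc(Cc4cc(Cc5ccccc5O)ccc4O)ccc3O)c(O)c21 | intermediate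
15 | salicyl alcohol (2-hydroxybenzyl alcohol) | OCc1ccccc1O | starting material
16 | ortho-quinone methide (6-methylidenecyclohexa-2,4-dien-1-one) | C=C1C=CC=CC1=O | intermediate (not isolated)
17 | sarmentosumin B, (2S)-5,7-dihydroxy-8-(2-hydroxybenzyl)-6-{2-hydroxy-5-[2-hydroxy-5-(2-hydroxybenzyl)benzyl]benzyl}-2-phenylchroman-4-one | O=C1C[C@@H](c2ccccc2)Oc2c(Cc3ccccc3O)c(O)c(Cc3cc(Cc4cc(Cc5ccccc5O)ccc4O)ccc3O)c(O)c21 | target

**Step count and risks**

Total step count: 8. Longest linear sequence: 8 steps (1 + 2 → 3 → 4 → 6 → 7 → 10 → 13 → 14 → 17).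

The three steps most likely to fail:

Step 7 (new regio- and enantioselective closure). If the Sc(OTf)3–pybox closure gives poor ee or a poor 6/8 ratio, give up catalyst control and resolve instead. This fallback sets out from 13 and comes back at 14. Chalcone 13 is cyclised with NaOAc in EtOH at rt to the racemic 6-substituted flavanone F1 together with the racemic 8-substituted regioisomer F2. F1 is separated on silica and resolved by preparative HPLC on a cellulose-based chiral phase into 14 and its (2R)-enantiomer F3. F2 and F3 are not lost: 5 M KOH opens both back to the chalcone polyanion, and cold acidification returns 13 for another pass.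

Step 6 (aldol on a hexaphenol polyanion; solubility and enolisation may be poor). The fallback reverses the order of aldol and side-chain attachment; it sets out from 8 and comes back at 13. Cheap 8 is condensed with 11 by the same LiN(SiMe3)2 protocol (4 equiv) through the aldol adduct F4 to 2',4',6'-trihydroxychalcone F5, isolated from cold acid. F5 (2 equiv) is then alkylated by 7 through 9 with TsOH·H2O (5 mol%) in HFIP/CH2Cl2 at 0 °C, where the acid-stable chalcone is not expected to close, giving 13. Any flavanone formed is reopened with cold KOH before the acid quench.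

Step 3 (the free phenol ring of 4 and of 6 can compete with the solvent for quinone methide 5, giving oligomers). The fallback masks every phenol and replaces the quinone methide by a benzylic cation; it sets out from 4 and comes back at 7. Diol 4 is peracetylated (Ac2O, pyridine, rt) to the triacetate F6. Its benzylic acetate is ionised with Sc(OTf)3 (5 mol%) in neat 1 at 60 °C and benzylates 1 at C5, giving the diacetate ester F7; both chain rings are now aryl acetates and cannot compete. LiAlH4 in THF then reduces the methyl ester and cleaves both acetates in one operation, giving 7 directly at the cost of one more step.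

**Further compounds**

F1 | step 7 | racemic 5,7-dihydroxy-6-{2-hydroxy-5-[2-hydroxy-5-(2-hydroxybenzyl)benzyl]benzyl}-2-phenylchroman-4-one | O=C1CC(c2ccccc2)Oc2cc(O)c(Cc3cc(Cc4cc(Cc5ccccc5O)ccc4O)ccc3O)c(O)c21
F2 | step 7 | racemic 5,7-dihydroxy-8-{2-hydroxy-5-[2-hydroxy-5-(2-hydroxybenzyl)benzyl]benzyl}-2-phenylchroman-4-one | O=C1CC(c2ccccc2)Oc2c(Cc3cc(Cc4cc(Cc5ccccc5O)ccc4O)ccc3O)c(O)cc(O)c21
F3 | step 7 | (2R)-5,7-dihydroxy-6-{2-hydroxy-5-[2-hydroxy-5-(2-hydroxybenzyl)benzyl]benzyl}-2-phenylchroman-4-one | O=C1C[C@H](c2ccccc2)Oc2cc(O)c(Cc3cc(Cc4cc(Cc5ccccc5O)ccc4O)ccc3O)c(O)c21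
F4 | step 6 | racemic 3-hydroxy-3-phenyl-1-(2,4,6-trihydroxyphenyl)propan-1-one | O=C(CC(O)c1ccccc1)c1c(O)cc(O)cc1O
F5 | step 6 | (E)-2',4',6'-trihydroxychalcone | O=C(/C=C/c1ccccc1)c1c(O)cc(O)cc1O
F6 | step 3 | 2-[(acetyloxy)methyl]-4-[2-(acetyloxy)benzyl]phenyl acetate | CC(=O)OCc1cc(Cc2ccccc2OC(C)=O)ccc1OC(C)=O
F7 | step 3 | methyl 5-{2-(acetyloxy)-5-[2-(acetyloxy)benzyl]benzyl}-2-hydroxybenzoate | COC(=O)c1cc(Cc2cc(Cc3ccccc3OC(C)=O)ccc2OC(C)=O)ccc1O
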